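The ratio I followed in these flasks was ρ, free nucleophile over electrophile, and my reckoning hung on what one target costs.

| setting | dusk | ash | maple |
|---|---|---|---|
| electrophile | 0.20 M | 0.20 M | 0.20 M |
| nucleophile | 1.6 equiv (fed, over 1.0 h) | 1.30 equiv (fed, over 1.0 h) | 1.70 equiv (fed, over 1.0 h) |
| remark | run made earlier |  |  |
| time |  | 2.0 h | 2.0 h |

dusk run (percent of the electrophile charged)

| time / min | electrophile / % | target / % |
|---|---|---|
| 8.00 | 100.2 | 0.6 |
| 20.0 | 97.3 | 3.1 |
| 40.0 | 90.0 | 9.8 |
| 60.0 | 79.6 | 20.1 |
| 80.0 | 70.4 | 29.4 |

(standard deviation of a reading: 0.3 percentage points)

- the numbers in the tables scatter by 0.3 percentage points (one standard deviation)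
- steps thought possible: electrophile + nucleophile -> acid set free + target; nucleophile + acid set free <-> protonated nucleophile; acid set free -> by-product carried off

- part of the electrophile that has reacted at the end, ash
- part of the electrophile that has reacted at the end, maple
- what raising the equivalents of nucleophile from its lowest to its highest value here does to the part of the electrophile that has reacted (changes below 5 percentage points count as none) (no change / it rises / it falls)

On the first rung of my ladder I put the binding of acid to nucleophile, which I assumed to be done as soon as acid appears, so I took each target to cost one electrophile and two nucleophiles. Free nucleophile was then the dosed amount less twice the target. In my reckoning, nucleophile minus twice electrophile stays constant after the feed, so ln ρ falls in a straight line, with slope k times the excess of twice a over b. Here k is the second-order constant of the coupling, a the electrophile charged and b the nucleophile charged. In dusk, ρ went from 1.51 at 60.0 min to 1.44 at 80.0 min, which read as 1.72 L mol⁻¹ h⁻¹, the coupling constant, a reading that carries the scatter.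

The next rung was the feed, 1.0 h. In ash, with the whole charge counted as if present at once, the coupling had a time scale of about 2.23 h, longer than the feed, and ρ had a longer one still, 4.15 h. I could not read the later fate of the acid from dusk, so I left it out.

During the feed the cost was a correction: at the end of the dusk feed, twice the target was a quarter of the dosed nucleophile. So I scaled the logarithm of the electrophile left by the equivalents, which left 83.1% in ash and 78.5% in maple. From there ash's ρ began at 1.16 and fell at 0.241 h⁻¹, reaching 0.910, so I expected 35.8% reacted. Maple's ρ began at 1.62 and reached 1.46, so I expected 44.6%.

The forecast gave 36% (33% to 41%) for ash and 45% (41% to 50%) for maple, with the trend it rises, on the ground that “each target formed costs two nucleophiles”.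

Ash reached 35.9% and maple 44.6%; the trend was it rises, by 8.7 percentage points.

    electrophile + nucleophile → acid set free + target (k = 4.80 × 10⁻⁴ L mol⁻¹ s⁻¹)
    nucleophile + acid set free ⇌ protonated nucleophile, settled at all times (K = 940 L mol⁻¹)
    acid set free → by-product carried off (k = 8.00 × 10⁻⁴ s⁻¹)

The passing of acid set free into by-product carried off made no difference to ash at the asked time. With 1.72 L mol⁻¹ h⁻¹, ash's ρ falls at 0.241 h⁻¹, and I carried that past the asked time.

For the ash flask left until 5.0 h, I reckoned ρ at 0.441, which gave 55.1% reacted. The computed flask gave 56.4%, with 0.0133 M of by-product carried off.

Readings and results come from a simulation from invented constants; noise was put on by code.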